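Everything rests on opening the pyranone (ring C) at two bonds, C4–C4a and O1–C2. Ring A, oxygenated at C5 and C7, then maps onto symmetrical phloroglucinol, while C2, C3 and C4 are the keto ester carbons of a 1-benzoxepin-5-one-4-carboxylate that already contains ring B, the oxepine ring and the R-configured C10. Fusing the two forms the aryl ketone bond through an acyl ketene and, by dehydrative addition of the flanking phenol to the oxepinone carbonyl, the pyranone, all in one operation and without a regiochemical question. The precursor is the tert-butyl ester of this keto ester with O-benzyl on ring B and a silylated tertiary alcohol; its stereocentre derives from L-glutamic acid by Mitsunobu inversion.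

Key step: step 8

Remark on the chemistry: flavone locants are used (ring A C4a–C8a, ring C O1–C4, ring B C1′–C6′); "oxepinoflavone" means the flavone whose C3 and C2′ are joined by CH2(C9)–CH(C10)–O into a seven-membered ring, with C10 carrying the C(CH3)2O group; TBS is tert-butyldimethylsilyl; keto ester 11 is drawn as its enol, since its keto form is a pair of C4 epimers that converge in step 8.

Step 1
Reactants: 1 methyl 2,4-dihydroxybenzoate
Product: 2 methyl 4-(benzyloxy)-2-hydroxybenzoate
Conditions: BnBr (1.05 equiv), K2CO3, acetone, reflux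
Reagents that add atoms: benzyl bromide, BrCc1ccccc1
Why: Williamson ether synthesis that should go to the 4-OH alone, because the 2-OH is held in a hydrogen bond to the ester carbonyl and is the less acidic and less nucleophilic phenol.

Step 2
Reactants: 3 L-glutamic acid 5-tert-butyl ester [(2S)-2-amino-5-tert-butoxy-5-oxopentanoic acid]
Product: 5 (2S)-5-tert-butoxy-2-hydroxy-5-oxopentanoic acid, via α-lactone 4 (not isolated)
Conditions: NaNO2, AcOH–H2O, 0 °C to rt
Reagents that add atoms: water, O
Why: Diazotisation of an α-amino acid, in which the carboxylate displaces dinitrogen to give the α-lactone and water reopens it at the same carbon, so that two inversions should leave the S configuration (overall retention).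

Step 3
Reactants: 5 (2S)-5-tert-butoxy-2-hydroxy-5-oxopentanoic acid
Product: 6 5-tert-butyl 1-methyl (2S)-2-hydroxypentanedioate
Conditions: MeI, KHCO3, DMF, rt
Reagents that add atoms: iodomethane, CI
Why: SN2 alkylation of the carboxylate, the only anion present under hydrogencarbonate, so the secondary alcohol and the stereocentre should stay untouched.

Step 4
Reactants: 2 methyl 4-(benzyloxy)-2-hydroxybenzoate; 6 5-tert-butyl 1-methyl (2S)-2-hydroxypentanedioate
Product: 7 5-tert-butyl 1-methyl (2R)-2-[5-(benzyloxy)-2-(methoxycarbonyl)phenoxy]pentanedioate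
Conditions: PPh3, DIAD, THF, 0 °C to rt
Reagents that add atoms: none
Why: Mitsunobu etherification, in which the phenol displaces the phosphonium-activated oxygen of the α-hydroxy ester by SN2 with inversion, turning the S carbinol into the R aryl ether.

Step 5
Reactants: 7 5-tert-butyl 1-methyl (2R)-2-[5-(benzyloxy)-2-(methoxycarbonyl)phenoxy]pentanedioate
Product: 9 tert-butyl (4R)-4-[5-(benzyloxy)-2-(methoxycarbonyl)phenoxy]-5-hydroxy-5-methylhexanoate, via methyl ketone 8 (not isolated)
Conditions: MeMgBr (2.3 equiv), THF, −78 to −20 °C; then H2O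
Reagents that add atoms: methylmagnesium bromide, C[Mg]Br
Why: Twofold Grignard addition that should single out the α-aryloxy methyl ester, the most electrophilic of the three esters (the benzoate is deactivated by its two oxygen donors and the tert-butyl ester is shielded), and that leaves the configuration of the ether carbon as set.

Step 6
Reactants: 9 tert-butyl (4R)-4-[5-(benzyloxy)-2-(methoxycarbonyl)phenoxy]-5-hydroxy-5-methylhexanoate
Product: 10 tert-butyl (4R)-4-[5-(benzyloxy)-2-(methoxycarbonyl)phenoxy]-5-[(tert-butyldimethylsilyl)oxy]-5-methylhexanoate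
Conditions: TBSOTf, 2,6-lutidine, CH2Cl2, −40 to 0 °C
Reagents that add atoms: tert-butyldimethylsilyl triflate, CC(C)(C)[Si](C)(C)OS(=O)(=O)C(F)(F)F
Why: Silylation with a silyl triflate, the standard way to cap a hindered tertiary alcohol, run cold and buffered with lutidine so that the tert-butyl ester should not be attacked.

Step 7
Reactants: 10 tert-butyl (4R)-4-[5-(benzyloxy)-2-(methoxycarbonyl)phenoxy]-5-[(tert-butyldimethylsilyl)oxy]-5-methylhexanoate
Product: 11 tert-butyl (2R)-8-(benzyloxy)-2-{2-[(tert-butyldimethylsilyl)oxy]propan-2-yl}-5-hydroxy-2,3-dihydro-1-benzoxepine-4-carboxylate (enol form of the 5-oxo keto ester)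
Conditions: KOtBu (2.5 equiv), THF, 0 °C to rt; then AcOH
Reagents that add atoms: none
Why: Dieckmann condensation of the only enolisable ester onto the aryl methyl ester, which closes the seven-membered ring and is driven by deprotonation of the keto ester, with tert-butoxide matched to the ester so that no ester exchange occurs and with the C2 hydrogen out of reach of the base.

Step 8
Reactants: 11 tert-butyl (2R)-8-(benzyloxy)-2-{2-[(tert-butyldimethylsilyl)oxy]propan-2-yl}-5-hydroxy-2,3-dihydro-1-benzoxepine-4-carboxylate; 12 phloroglucinol (benzene-1,3,5-triol)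
Product: 15 (10R)-4′-O-benzyl-5,7-dihydroxy-oxepinoflavone TBS ether, via acyl ketene 13 (not isolated), via 2-acylphloroglucinol 14 (not isolated)
Conditions: anhydrous phloroglucinol (3 equiv), Ph2O, 160 °C then 230 °C, Ar stream (tBuOH and H2O distilled off)
Reagents that add atoms: none
Why: Heat makes the enol of 11 shed tert-butanol through a six-membered transition state to α-oxo ketene 13, which acylates phloroglucinol, either straight at carbon or through the aryl ester and a thermal O-to-C acyl shift, to give 1,3-diketone 14 (bond C4–C4a); a hydroxyl ortho to the new acyl group then adds to the oxepinone carbonyl and water leaves (bond O1–C2). The closest known reaction type is the Mentzer pyrone synthesis, the uncatalysed thermal condensation of phloroglucinol with α-substituted β-keto esters and aroylacetates to 5,7-dihydroxychromones and flavones. The single ring formed, the pyranone, closes by 6-exo-trig attack of the phenol oxygen on the ketone followed by dehydration to the aromatic pyranone. No stereocentre is created, and the existing centre C10 carries only an ether oxygen and no enolisable hydrogen, so heat should not erode it. The selectivity needed is chromone rather than coumarin, which the lack of an acid catalyst, the substituent on the α-carbon and the poorly electrophilic ketone (conjugated to the dioxygenated ring B) should secure, while the equivalence of the three phloroglucinol carbons leaves one possible acylation site. Excess phloroglucinol should curb a second acylation, the tert-butyl ester lowers the temperature of ketene release, and the silyl cap on the tertiary oxygen rules out internal lactonisation of the ketene.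

Step 9
Reactants: 15 (10R)-4′-O-benzyl-5,7-dihydroxy-oxepinoflavone TBS ether; 16 3-chloro-3-methylbut-1-yne
Product: 19 (10R)-4′-O-benzyl-5-hydroxy-2″,2″-dimethylpyrano[2,3-h]oxepinoflavone TBS ether (pyran oxygen on C7 and pyran CH=CH on C8), via propargyl ether 17 (not isolated), via allenyl phenol 18 (not isolated)
Conditions: 16 (2 equiv), K2CO3 (2 equiv), DMF, 65 °C, sealed tube; then 130 °C
Reagents that add atoms: none
Why: Alkylation of the acidic 7-OH (the 5-OH is held in a hydrogen bond to C4=O) by the tertiary propargylic chloride, then an aromatic propargyl Claisen rearrangement, which in 5-hydroxy-7-oxy chromones, xanthones and acridones goes to C8 across the C7–C8 bond of higher π-bond order, followed by 1,5-hydrogen shift and 6π oxa-electrocyclisation of allene 18, should give the angular 2,2-dimethylchromene.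

Step 10
Reactants: 19 (10R)-4′-O-benzyl-5-hydroxy-2″,2″-dimethylpyrano[2,3-h]oxepinoflavone TBS ether
Product: 20 (10R)-4′,5-dihydroxy-2″,2″-dimethylpyrano[2,3-h]oxepinoflavone TBS ether
Conditions: BCl3 (4 equiv), C6HMe5 (5 equiv), CH2Cl2, −78 °C; then H2O
Reagents that add atoms: none
Why: BCl3 cleaves the aryl benzyl ether at −78 °C while pentamethylbenzene captures the benzyl cation by Friedel–Crafts alkylation, a low-temperature debenzylation under which alkenes and silyl ethers are known to survive, the 5-OH being merely held as a boron chelate until work-up.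

Step 11
Reactants: 20 (10R)-4′,5-dihydroxy-2″,2″-dimethylpyrano[2,3-h]oxepinoflavone TBS ether
Product: 21 CNP0329736.1, the target
Conditions: TBAF (4 equiv), THF, 50 °C; then AcOH
Reagents that add atoms: none
Why: Fluoride-induced Si–O cleavage, driven by the strong Si–F bond, should free the tertiary alcohol without touching the chromene, the aryl ethers or the C10 stereocentre, which gives the target.

Compound list
1 | methyl 2,4-dihydroxybenzoate | COC(=O)c1ccc(O)cc1O | starting material
2 | methyl 4-(benzyloxy)-2-hydroxybenzoate | COC(=O)c1ccc(OCc2ccccc2)cc1O | intermediate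
3 | L-glutamic acid 5-tert-butyl ester, (2S)-2-amino-5-tert-butoxy-5-oxopentanoic acid | CC(C)(C)OC(=O)CC[C@H](N)C(=O)O | starting material
4 | tert-butyl 3-[(2R)-3-oxooxiran-2-yl]propanoate (α-lactone formed in the flask) | CC(C)(C)OC(=O)CC[C@H]1OC1=O | intermediate
5 | (2S)-5-tert-butoxy-2-hydroxy-5-oxopentanoic acid | CC(C)(C)OC(=O)CC[C@H](O)C(=O)O | intermediate
6 | 5-tert-butyl 1-methyl (2S)-2-hydroxypentanedioate | CC(C)(C)OC(=O)CC[C@H](O)C(=O)OC | intermediate
7 | 5-tert-butyl 1-methyl (2R)-2-[5-(benzyloxy)-2-(methoxycarbonyl)phenoxy]pentanedioate | CC(C)(C)OC(=O)CC[C@@H](Oc1cc(OCc2ccccc2)ccc1C(=O)OC)C(=O)OC | intermediate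
8 | tert-butyl (4R)-4-[5-(benzyloxy)-2-(methoxycarbonyl)phenoxy]-5-oxohexanoate (methyl ketone formed in the flask) | CC(C)(C)OC(=O)CC[C@@H](Oc1cc(OCc2ccccc2)ccc1C(=O)OC)C(C)=O | intermediate
9 | tert-butyl (4R)-4-[5-(benzyloxy)-2-(methoxycarbonyl)phenoxy]-5-hydroxy-5-methylhexanoate | CC(C)(C)OC(=O)CC[C@@H](Oc1cc(OCc2ccccc2)ccc1C(=O)OC)C(C)(C)O | intermediate
10 | tert-butyl (4R)-4-[5-(benzyloxy)-2-(methoxycarbonyl)phenoxy]-5-[(tert-butyldimethylsilyl)oxy]-5-methylhexanoate | CC(C)(C)OC(=O)CC[C@@H](Oc1cc(OCc2ccccc2)ccc1C(=O)OC)C(C)(C)O[Si](C)(C)C(C)(C)C | intermediate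
11 | tert-butyl (2R)-8-(benzyloxy)-2-{2-[(tert-butyldimethylsilyl)oxy]propan-2-yl}-5-hydroxy-2,3-dihydro-1-benzoxepine-4-carboxylate (enol of the 5-oxo keto ester) | CC(C)(C)OC(=O)C1=C(O)c2ccc(OCc3ccccc3)cc2O[C@@H](C(C)(C)O[Si](C)(C)C(C)(C)C)C1 | intermediate
12 | phloroglucinol (benzene-1,3,5-triol) | Oc1cc(O)cc(O)c1 | starting material
13 | (2R)-8-(benzyloxy)-2-{2-[(tert-butyldimethylsilyl)oxy]propan-2-yl}-4-(oxomethylidene)-3,4-dihydro-1-benzoxepin-5(2H)-one (α-oxo ketene formed in the flask) | O=C=C1C[C@H](C(C)(C)O[Si](C)(C)C(C)(C)C)Oc2cc(OCc3ccccc3)ccc2C1=O | intermediate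
14 | (2R)-8-(benzyloxy)-2-{2-[(tert-butyldimethylsilyl)oxy]propan-2-yl}-4-(2,4,6-trihydroxybenzoyl)-3,4-dihydro-1-benzoxepin-5(2H)-one (C4 epimers, formed in the flask) | Oc1cc(O)c(C(=O)C2C[C@H](C(C)(C)O[Si](C)(C)C(C)(C)C)Oc3cc(OCc4ccccc4)ccc3C2=O)c(O)c1 | intermediate
15 | (10R)-4′-O-benzyl-5,7-dihydroxy-oxepinoflavone TBS ether: flavone with 5-OH, 7-OH, 4′-OBn and the bridge C3–CH2–CH[C(CH3)2OTBS]–O–C2′ | Oc1cc(O)c2c(=O)c3c(oc2c1)-c1ccc(OCc2ccccc2)cc1O[C@@H](C(C)(C)O[Si](C)(C)C(C)(C)C)C3 | intermediate
16 | 3-chloro-3-methylbut-1-yne | C#CC(C)(C)Cl | starting material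
17 | 7-O-(2-methylbut-3-yn-2-yl) ether of 15 (formed in the flask) | C#CC(C)(C)Oc1cc(O)c2c(=O)c3c(oc2c1)-c1ccc(OCc2ccccc2)cc1O[C@@H](C(C)(C)O[Si](C)(C)C(C)(C)C)C3 | intermediate
18 | 8-(3-methylbuta-1,2-dien-1-yl) derivative of 15 with free 5-OH and 7-OH (formed in the flask) | CC(C)=C=Cc1c(O)cc(O)c2c(=O)c3c(oc12)-c1ccc(OCc2ccccc2)cc1O[C@@H](C(C)(C)O[Si](C)(C)C(C)(C)C)C3 | intermediate
19 | (10R)-4′-O-benzyl-5-hydroxy-2″,2″-dimethylpyrano[2,3-h]oxepinoflavone TBS ether (2,2-dimethyl-2H-pyran fused with its oxygen on C7 and its CH=CH on C8) | CC1(C)C=Cc2c(cc(O)c3c(=O)c4c(oc23)-c2ccc(OCc5ccccc5)cc2O[C@@H](C(C)(C)O[Si](C)(C)C(C)(C)C)C4)O1 | intermediate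
20 | (10R)-4′,5-dihydroxy-2″,2″-dimethylpyrano[2,3-h]oxepinoflavone TBS ether | CC1(C)C=Cc2c(cc(O)c3c(=O)c4c(oc23)-c2ccc(O)cc2O[C@@H](C(C)(C)O[Si](C)(C)C(C)(C)C)C4)O1 | intermediate
21 | CNP0329736.1: (10R)-4′,5-dihydroxy-10-(2-hydroxypropan-2-yl)-2″,2″-dimethylpyrano[2,3-h]oxepinoflavone | CC1(C)C=Cc2c(cc(O)c3c(=O)c4c(oc23)-c2ccc(O)cc2O[C@@H](C(C)(C)O)C4)O1 | target

Total step count: 11. Longest linear sequence: 10 steps (steps 2 to 11, from 3).

Steps most likely to fail

1. Step 8 (key step). The acyl ketene may be lost to hydrolytic decarboxylation by the water of condensation, or the closure may take the Pechmann course by C–C bond formation at the ketone. The silyl group may also migrate to a phenol at 230 °C, so that the tertiary alcohol captures the ketene. The fallback sets out from 11 and comes back at 15; it builds ring C from the opposite side, by ketone acylation and ring closure at O1–C8a.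
 - Heating 11 in wet DMSO at 150 °C would remove the ester carbon and give the benzoxepinone ketone F1.
 - Its lithium enolate (LiN(SiMe3)2, THF, −78 °C) would be C-acylated with commercial 2,4,6-trifluorobenzoyl chloride to the 1,3-diketone F2.
 - K2CO3 in DMF at 80 °C would close the pyranone by intramolecular SNAr of the enolate oxygen on an ortho C–F bond and give the 5,7-difluoro oxepinoflavone F3.
 - Allyl alcohol and NaH in THF would replace both carbonyl-activated fluorides and give the 5,7-bis(allyloxy) oxepinoflavone F4.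
 - Catalytic Pd(PPh3)4 with morpholine would remove the allyl groups and return to 15.

2. Step 9. The Claisen rearrangement may deliver the propargyl unit to C6 instead of C8, which leads to linear annulation. The fallback sets out from 17, isolated for this purpose by stopping step 9 after the 65 °C stage, and comes back at 19.
 - Iodination with benzyltrimethylammonium dichloroiodate and CaCO3 in CH2Cl2–MeOH, which in 5-hydroxy-7-alkoxyflavones goes to C6, would block that carbon as the 6-iodo propargyl ether F5.
 - Heating in DMF at 130 °C would then leave only C8 open to the rearrangement and give the 6-iodo angular chromene F6.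
 - Hydrodeiodination with catalytic Pd(PPh3)4 and HCO2Na in DMF at 80 °C would return to 19.

3. Step 10. The Lewis acid may ionise the tertiary allylic ether of the new pyran ring, or strip the silyl ether ahead of the benzyl group. The fallback sets out from 15 and comes back at 20; it removes the benzyl group before any alkene exists.
 - Hydrogenolysis of 15 (H2, Pd/C, EtOAc–MeOH) would give the 4′,5,7-trihydroxy oxepinoflavone TBS ether F7.
 - One equivalent of K2CO3 with 16 in DMF at 65 °C would alkylate the most acidic hydroxyl, 7-OH, to the 7-O-propargyl ether F8.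
 - Heating at 130 °C would rearrange and cyclise F8 as in step 9 and return to 20.

Further compounds
F1 | step 8 | (2R)-8-(benzyloxy)-2-{2-[(tert-butyldimethylsilyl)oxy]propan-2-yl}-3,4-dihydro-1-benzoxepin-5(2H)-one | O=C1CC[C@H](C(C)(C)O[Si](C)(C)C(C)(C)C)Oc2cc(OCc3ccccc3)ccc21
F2 | step 8 | (2R)-8-(benzyloxy)-2-{2-[(tert-butyldimethylsilyl)oxy]propan-2-yl}-4-(2,4,6-trifluorobenzoyl)-3,4-dihydro-1-benzoxepin-5(2H)-one (C4 epimers) | O=C(c1c(F)cc(F)cc1F)C1C[C@H](C(C)(C)O[Si](C)(C)C(C)(C)C)Oc2cc(OCc3ccccc3)ccc2C1=O
F3 | step 8 | (10R)-4′-O-benzyl-5,7-difluoro-oxepinoflavone TBS ether | Fc1cc(F)c2c(=O)c3c(oc2c1)-c1ccc(OCc2ccccc2)cc1O[C@@H](C(C)(C)O[Si](C)(C)C(C)(C)C)C3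
F4 | step 8 | (10R)-5,7-bis(allyloxy)-4′-O-benzyl-oxepinoflavone TBS ether | C=CCOc1cc(OCC=C)c2c(=O)c3c(oc2c1)-c1ccc(OCc2ccccc2)cc1O[C@@H](C(C)(C)O[Si](C)(C)C(C)(C)C)C3
F5 | step 9 | 6-iodo derivative of propargyl ether 17 | C#CC(C)(C)Oc1c(I)c(O)c2c(=O)c3c(oc2c1)-c1ccc(OCc2ccccc2)cc1O[C@@H](C(C)(C)O[Si](C)(C)C(C)(C)C)C3
F6 | step 9 | 6-iodo derivative of chromene 19 | CC1(C)C=Cc2c(c(I)c(O)c3c(=O)c4c(oc23)-c2ccc(OCc5ccccc5)cc2O[C@@H](C(C)(C)O[Si](C)(C)C(C)(C)C)C4)O1
F7 | step 10 | (10R)-4′,5,7-trihydroxy-oxepinoflavone TBS ether | Oc1cc(O)c2c(=O)c3c(oc2c1)-c1ccc(O)cc1O[C@@H](C(C)(C)O[Si](C)(C)C(C)(C)C)C3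
F8 | step 10 | 7-O-(2-methylbut-3-yn-2-yl) ether of F7 | C#CC(C)(C)Oc1cc(O)c2c(=O)c3c(oc2c1)-c1ccc(O)cc1O[C@@H](C(C)(C)O[Si](C)(C)C(C)(C)C)C3
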